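**Retrosynthetic overview**
1. The C10 methylidene is made last, by Horner–Wadsworth–Emmons reaction of a β-ketophosphonate with formaldehyde; the C1 methyl ester comes from a CH2OH group (oxidation, methylation).
2. The 1,2-dioxane (the only ring) comes from diimide reduction of a 3,6-dihydro-1,2-dioxine, made by [4+2] cycloaddition of singlet oxygen to an (E,E)-C3=C4–C5=C6 diene. Suprafacial addition sets C3/C6 cis; the C2 centre selects the face.
3. The keto-phosphonate chain (C9–C14) comes from acylation of a lithiated (5-hydroxy-5-methylhexyl)phosphonate by the diene ester.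
4. The (E,E)-diene ester comes from a Johnson–Claisen [3,3] rearrangement of a bis-allylic alcohol (C7–C8 bond, E-trisubstituted C5=C6), built from the Roche aldehyde by Wittig and isopropenyl Grignard reactions.
5. C2 is bought in (R)-Roche ester. The ring is formed once (step 10) and saturated in step 11.

Assumption: atom labels C1–C14 follow the target chain (C1 ester carbon, C2 the CH(CH3), C3 and C6 the ring carbons, C9 the ketone, C10 the methylidene-bearing carbon, C14 the carbinol carbon); commercial reagents are given by name and SMILES on the reagent line and carry no compound number.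
Note: 5–7 are mixtures at the carbinol carbon and 13–20 at the phosphonate-bearing carbon. Both centres are destroyed later (steps 5 and 14) and are left unspecified in the SMILES.

**Route**

Step 1
Reactants: 1 methyl (R)-3-hydroxy-2-methylpropanoate ((R)-Roche ester)
Product: 2 methyl (R)-3-[(tert-butyldimethylsilyl)oxy]-2-methylpropanoate
Conditions: TBSCl, imidazole, DMF, 0 °C to rt
Reagents that add atoms: tert-butyldimethylsilyl chloride, CC(C)(C)[Si](C)(C)Cl
Why: Standard imidazole-promoted silylation of the primary alcohol; the bought C2 stereocentre is untouched.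

Step 2
Reactants: 2 methyl (R)-3-[(tert-butyldimethylsilyl)oxy]-2-methylpropanoate
Product: 3 (R)-3-[(tert-butyldimethylsilyl)oxy]-2-methylpropanal
Conditions: DIBAL-H (1.05 equiv), CH2Cl2, −78 °C; Rochelle salt work-up; used crude
Reagents that add atoms: none
Why: Low-temperature DIBAL-H half-reduction stops at the aluminium hemiacetal and gives the Roche aldehyde without epimerising the α-centre.

Step 3
Reactants: 3 (R)-3-[(tert-butyldimethylsilyl)oxy]-2-methylpropanal
Product: 4 (2E,4S)-5-[(tert-butyldimethylsilyl)oxy]-4-methylpent-2-enal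
Conditions: Ph3P=CHCHO (1.2 equiv), toluene, 80 °C
Reagents that add atoms: (triphenylphosphoranylidene)acetaldehyde, O=CC=P(c1ccccc1)(c1ccccc1)c1ccccc1
Why: Wittig olefination with the stabilised formylmethylene ylide gives the (E)-enal under neutral conditions that spare the α-stereocentre.

Step 4
Reactants: 4 (2E,4S)-5-[(tert-butyldimethylsilyl)oxy]-4-methylpent-2-enal
Product: 5 (3RS,4E,6S)-7-[(tert-butyldimethylsilyl)oxy]-2,6-dimethylhepta-1,4-dien-3-ol
Conditions: isopropenylmagnesium bromide (1.3 equiv), THF, −78 °C; aq. NH4Cl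
Reagents that add atoms: isopropenylmagnesium bromide, C=C(C)[Mg]Br
Why: Grignard 1,2-addition to the enal; the new carbinol centre forms as a mixture and is erased in step 5.

Step 5
Reactants: 5 (3RS,4E,6S)-7-[(tert-butyldimethylsilyl)oxy]-2,6-dimethylhepta-1,4-dien-3-ol
Product: 8 ethyl (4E,6E,8S)-9-[(tert-butyldimethylsilyl)oxy]-4,8-dimethylnona-4,6-dienoate, via mixed orthoester 6 (not isolated), via ketene acetal 7 (not isolated)
Conditions: MeC(OEt)3 (8 equiv), EtCO2H (10 mol%), 135 °C, EtOH distilled off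
Reagents that add atoms: triethyl orthoacetate, CCOC(C)(OCC)OCC
Why: Johnson–Claisen [3,3]-sigmatropic rearrangement through a chair transition state with the alkenyl group equatorial forms the C7–C8 bond at the unhindered CH2 terminus and the (E)-C5=C6 alkene, so both carbinol epimers converge on one (E,E)-diene.

Step 6
Reactants: 9 ethyl 5-bromopentanoate
Product: 10 ethyl 5-(diethoxyphosphoryl)pentanoate
Conditions: P(OEt)3 (1.5 equiv), neat, 150 °C, EtBr distilled off
Reagents that add atoms: triethyl phosphite, CCOP(OCC)OCC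
Why: Michaelis–Arbuzov reaction of an unhindered primary bromide.

Step 7
Reactants: 10 ethyl 5-(diethoxyphosphoryl)pentanoate
Product: 11 diethyl (5-hydroxy-5-methylhexyl)phosphonate
Conditions: MeMgBr (2.5 equiv), THF, −20 to 0 °C; aq. NH4Cl
Reagents that add atoms: methylmagnesium bromide, C[Mg]Br
Why: Double Grignard addition to the ester is much faster than attack at the diethyl phosphonate and gives the tertiary alcohol (C14).

Step 8
Reactants: 8 ethyl (4E,6E,8S)-9-[(tert-butyldimethylsilyl)oxy]-4,8-dimethylnona-4,6-dienoate; 11 diethyl (5-hydroxy-5-methylhexyl)phosphonate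
Product: 13 diethyl [(10E,12E,14S)-15-[(tert-butyldimethylsilyl)oxy]-2-hydroxy-2,10,14-trimethyl-7-oxopentadeca-10,12-dien-6-yl]phosphonate, via dilithiated phosphonate 12 (not isolated)
Conditions: 11 (2.3 equiv), n-BuLi (4.6 equiv), THF, −78 °C; then 8, −78 to −20 °C; aq. NH4Cl
Reagents that add atoms: none
Why: Claisen-type acylation of the α-lithiated phosphonate by the ethyl ester forms the C9–C10 bond (the second equivalent of carbanion deprotonates the β-ketophosphonate formed); diene and silyl ether are inert.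

Step 9
Reactants: 13 diethyl [(10E,12E,14S)-15-[(tert-butyldimethylsilyl)oxy]-2-hydroxy-2,10,14-trimethyl-7-oxopentadeca-10,12-dien-6-yl]phosphonate
Product: 14 diethyl [(10E,12E,14S)-2,15-dihydroxy-2,10,14-trimethyl-7-oxopentadeca-10,12-dien-6-yl]phosphonate
Conditions: HF·pyridine, pyridine, THF, 0 °C to rt
Reagents that add atoms: none
Why: Fluoride desilylation frees the homoallylic primary alcohol that is needed to steer the oxygenation.

Step 10
Reactants: 14 diethyl [(10E,12E,14S)-2,15-dihydroxy-2,10,14-trimethyl-7-oxopentadeca-10,12-dien-6-yl]phosphonate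
Product: 15 diethyl [8-hydroxy-1-{(3S,6S)-6-[(2R)-1-hydroxypropan-2-yl]-3-methyl-3,6-dihydro-1,2-dioxin-3-yl}-8-methyl-3-oxononan-4-yl]phosphonate
Conditions: O2, TPP (1 mol%), visible light, CH2Cl2, −40 °C; chromatography on neutral silica
Reagents that add atoms: oxygen (used as singlet oxygen), O=O
Why: The [4+2] cycloaddition of singlet oxygen to the (E,E)-diene is suprafacial, so the C3 side chain and the C6 chain end up cis, and the bought C2 centre selects the face by hydrogen-bond delivery from its CH2OH arm in the H-eclipsed allylic conformer (selectivity expected to be modest; the facial isomer and ene hydroperoxides are removed by chromatography).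

Step 11
Reactants: 15 diethyl [8-hydroxy-1-{(3S,6S)-6-[(2R)-1-hydroxypropan-2-yl]-3-methyl-3,6-dihydro-1,2-dioxin-3-yl}-8-methyl-3-oxononan-4-yl]phosphonate
Product: 16 diethyl [8-hydroxy-1-{(3R,6S)-6-[(2R)-1-hydroxypropan-2-yl]-3-methyl-1,2-dioxan-3-yl}-8-methyl-3-oxononan-4-yl]phosphonate
Conditions: KO2CN=NCO2K (15 equiv), AcOH (30 equiv, slow addition), CH2Cl2/MeOH, 0 °C to rt
Reagents that add atoms: none
Why: Diimide generated in situ transfers H2 concertedly to the cis-disubstituted ring alkene and leaves the O–O bond, ketone and phosphonate alone, under acidic conditions that avoid Kornblum–DeLaMare cleavage.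

Step 12
Reactants: 16 diethyl [8-hydroxy-1-{(3R,6S)-6-[(2R)-1-hydroxypropan-2-yl]-3-methyl-1,2-dioxan-3-yl}-8-methyl-3-oxononan-4-yl]phosphonate
Product: 18 (2S)-2-{(3S,6R)-6-[4-(diethoxyphosphoryl)-8-hydroxy-8-methyl-3-oxononyl]-6-methyl-1,2-dioxan-3-yl}propanoic acid, via aldehyde 17 (not isolated)
Conditions: TEMPO (0.2 equiv), PhI(OAc)2 (2.5 equiv), MeCN/H2O 1:1, rt
Reagents that add atoms: water, O
Why: TEMPO/PhI(OAc)2 oxidation (Epp–Widlanski) takes the primary alcohol through the aldehyde hydrate to the acid under mildly acidic conditions that tolerate the peroxide and tertiary alcohol and should not epimerise C2.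

Step 13
Reactants: 18 (2S)-2-{(3S,6R)-6-[4-(diethoxyphosphoryl)-8-hydroxy-8-methyl-3-oxononyl]-6-methyl-1,2-dioxan-3-yl}propanoic acid
Product: 19 methyl (2S)-2-{(3S,6R)-6-[4-(diethoxyphosphoryl)-8-hydroxy-8-methyl-3-oxononyl]-6-methyl-1,2-dioxan-3-yl}propanoate
Conditions: TMSCHN2 (1.5 equiv), toluene/MeOH 4:1, 0 °C
Reagents that add atoms: trimethylsilyldiazomethane, C[Si](C)(C)C=[N+]=[N-]
Why: Neutral O-methylation of the carboxylic acid; the much less acidic β-ketophosphonate and the tertiary alcohol do not react.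

Step 14
Reactants: 19 methyl (2S)-2-{(3S,6R)-6-[4-(diethoxyphosphoryl)-8-hydroxy-8-methyl-3-oxononyl]-6-methyl-1,2-dioxan-3-yl}propanoate
Product: 21 aikupikoxide D = methyl (2S)-2-[(3S,6R)-6-(8-hydroxy-8-methyl-4-methylidene-3-oxononyl)-6-methyl-1,2-dioxan-3-yl]propanoate, via hydroxymethyl adduct 20 (not isolated)
Conditions: 37% aq. HCHO (excess), K2CO3 (2 equiv), THF/H2O, 0 °C to rt
Reagents that add atoms: formaldehyde, C=O
Why: Horner–Wadsworth–Emmons olefination of the β-ketophosphonate with formaldehyde (Villieras conditions) places the methylidene regiospecifically at C10 under carbonate base mild enough for the dioxane and the ester.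

**Compound list**
1 | methyl (R)-3-hydroxy-2-methylpropanoate | COC(=O)[C@H](C)CO | starting material
2 | methyl (R)-3-[(tert-butyldimethylsilyl)oxy]-2-methylpropanoate | COC(=O)[C@H](C)CO[Si](C)(C)C(C)(C)C | intermediate
3 | (R)-3-[(tert-butyldimethylsilyl)oxy]-2-methylpropanal | O=C[C@H](C)CO[Si](C)(C)C(C)(C)C | intermediate
4 | (2E,4S)-5-[(tert-butyldimethylsilyl)oxy]-4-methylpent-2-enal | O=C/C=C/[C@H](C)CO[Si](C)(C)C(C)(C)C | intermediate
5 | (3RS,4E,6S)-7-[(tert-butyldimethylsilyl)oxy]-2,6-dimethylhepta-1,4-dien-3-ol | C=C(C)C(O)/C=C/[C@H](C)CO[Si](C)(C)C(C)(C)C | intermediate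
6 | mixed orthoester of 5: tert-butyl{[(2S,3E)-5-(1,1-diethoxyethoxy)-2,6-dimethylhepta-3,6-dien-1-yl]oxy}dimethylsilane | C=C(C)C(OC(C)(OCC)OCC)/C=C/[C@H](C)CO[Si](C)(C)C(C)(C)C | intermediate
7 | ketene acetal: tert-butyl{[(2S,3E)-5-[(1-ethoxyethenyl)oxy]-2,6-dimethylhepta-3,6-dien-1-yl]oxy}dimethylsilane | C=C(C)C(OC(=C)OCC)/C=C/[C@H](C)CO[Si](C)(C)C(C)(C)C | intermediate
8 | ethyl (4E,6E,8S)-9-[(tert-butyldimethylsilyl)oxy]-4,8-dimethylnona-4,6-dienoate | CCOC(=O)CC/C(C)=C/C=C/[C@H](C)CO[Si](C)(C)C(C)(C)C | intermediate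
9 | ethyl 5-bromopentanoate | CCOC(=O)CCCCBr | starting material
10 | ethyl 5-(diethoxyphosphoryl)pentanoate | CCOC(=O)CCCCP(=O)(OCC)OCC | intermediate
11 | diethyl (5-hydroxy-5-methylhexyl)phosphonate | CCOP(=O)(OCC)CCCCC(C)(C)O | intermediate
12 | dilithiated 11 (lithium alkoxide and α-phosphonyl carbanion) | [Li+].[Li+].CCOP(=O)(OCC)[CH-]CCCC(C)(C)[O-] | intermediate
13 | diethyl [(10E,12E,14S)-15-[(tert-butyldimethylsilyl)oxy]-2-hydroxy-2,10,14-trimethyl-7-oxopentadeca-10,12-dien-6-yl]phosphonate | CCOP(=O)(OCC)C(CCCC(C)(C)O)C(=O)CC/C(C)=C/C=C/[C@H](C)CO[Si](C)(C)C(C)(C)C | intermediate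
14 | diethyl [(10E,12E,14S)-2,15-dihydroxy-2,10,14-trimethyl-7-oxopentadeca-10,12-dien-6-yl]phosphonate | CCOP(=O)(OCC)C(CCCC(C)(C)O)C(=O)CC/C(C)=C/C=C/[C@H](C)CO | intermediate
15 | diethyl [8-hydroxy-1-{(3S,6S)-6-[(2R)-1-hydroxypropan-2-yl]-3-methyl-3,6-dihydro-1,2-dioxin-3-yl}-8-methyl-3-oxononan-4-yl]phosphonate | CCOP(=O)(OCC)C(CCCC(C)(C)O)C(=O)CC[C@@]1(C)C=C[C@@H]([C@H](C)CO)OO1 | intermediate
16 | diethyl [8-hydroxy-1-{(3R,6S)-6-[(2R)-1-hydroxypropan-2-yl]-3-methyl-1,2-dioxan-3-yl}-8-methyl-3-oxononan-4-yl]phosphonate | CCOP(=O)(OCC)C(CCCC(C)(C)O)C(=O)CC[C@@]1(C)CC[C@@H]([C@H](C)CO)OO1 | intermediate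
17 | (2S)-2-{(3S,6R)-6-[4-(diethoxyphosphoryl)-8-hydroxy-8-methyl-3-oxononyl]-6-methyl-1,2-dioxan-3-yl}propanal | CCOP(=O)(OCC)C(CCCC(C)(C)O)C(=O)CC[C@@]1(C)CC[C@@H]([C@H](C)C=O)OO1 | intermediate
18 | (2S)-2-{(3S,6R)-6-[4-(diethoxyphosphoryl)-8-hydroxy-8-methyl-3-oxononyl]-6-methyl-1,2-dioxan-3-yl}propanoic acid | CCOP(=O)(OCC)C(CCCC(C)(C)O)C(=O)CC[C@@]1(C)CC[C@@H]([C@H](C)C(=O)O)OO1 | intermediate
19 | methyl (2S)-2-{(3S,6R)-6-[4-(diethoxyphosphoryl)-8-hydroxy-8-methyl-3-oxononyl]-6-methyl-1,2-dioxan-3-yl}propanoate | CCOP(=O)(OCC)C(CCCC(C)(C)O)C(=O)CC[C@@]1(C)CC[C@@H]([C@H](C)C(=O)OC)OO1 | intermediate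
20 | methyl (2S)-2-{(3S,6R)-6-[4-(diethoxyphosphoryl)-8-hydroxy-4-(hydroxymethyl)-8-methyl-3-oxononyl]-6-methyl-1,2-dioxan-3-yl}propanoate | CCOP(=O)(OCC)C(CO)(CCCC(C)(C)O)C(=O)CC[C@@]1(C)CC[C@@H]([C@H](C)C(=O)OC)OO1 | intermediate
21 | aikupikoxide D, methyl (2S)-2-[(3S,6R)-6-(8-hydroxy-8-methyl-4-methylidene-3-oxononyl)-6-methyl-1,2-dioxan-3-yl]propanoate | C=C(CCCC(C)(C)O)C(=O)CC[C@@]1(C)CC[C@@H]([C@H](C)C(=O)OC)OO1 | target

**Step count**
Total steps: 14. Longest linear sequence: 12 (steps 1–5 and 8–14 from 1); the phosphonate branch (steps 6–7) joins at step 8.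

**Three steps most likely to fail**

Step 10 (singlet-oxygen cycloaddition) is the weakest step. The C6 terminus of the diene carries an inward methyl group, so the ene reaction at C5=C6 competes; I expect only about one third to one half of the material as endoperoxide. Facial control by a homoallylic OH is also weak, perhaps 2–3:1. Fallback, setting out from aldehyde 3 and returning at 16, builds the O–O ring stepwise instead of by cycloaddition. Aldehyde 3 is allylated under Felkin control (allyltrimethylsilane, BF3·OEt2, CH2Cl2, −78 °C) to the syn homoallylic alcohol (2R,3R)-1-[(tert-butyldimethylsilyl)oxy]-2-methylhex-5-en-3-ol F1. Commercial ethyl 4-methylpent-4-enoate is acylated with 12 as in step 8 to give the keto phosphonate diethyl (2-hydroxy-2,10-dimethyl-7-oxoundec-10-en-6-yl)phosphonate F2. Cross-metathesis of F1 with excess F2 (Hoveyda–Grubbs II, CH2Cl2, 40 °C) gives the trisubstituted alkene F3 (E/Z immaterial). Mesylation (MsCl, Et3N, 0 °C) gives the secondary mesylate F4. Mukaiyama–Isayama hydroperoxysilylation (Co(thd)2, O2, Et3SiH) gives the tertiary triethylsilyl peroxide F5 as both C6 epimers. TBAF then frees the peroxide anion and the primary alcohol, and 6-exo-tet SN2 closure with inversion at C3 gives 16 together with its C6 epimer, which is separated. In this fallback C3 is fixed by the Roche centre, but C6 is not controlled.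

Step 5 (Johnson–Claisen) is the second risk. The bis-allylic alcohol 5 can ionise or transpose under acid at 135 °C, and some rearrangement through the other allyl arm is possible. Fallback, setting out from enal 4 and returning at 8, is a linear olefination–alkylation sequence with no acid and no rearrangement. Wittig reaction of 4 with ethyl 2-(triphenylphosphoranylidene)propanoate gives the dienoate ethyl (2E,4E,6S)-7-[(tert-butyldimethylsilyl)oxy]-2,6-dimethylhepta-2,4-dienoate F6. DIBAL-H reduction gives the dienol (2E,4E,6S)-7-[(tert-butyldimethylsilyl)oxy]-2,6-dimethylhepta-2,4-dien-1-ol F7. Appel bromination (CBr4, PPh3) gives the dienyl bromide {[(2S,3E,5E)-7-bromo-2,6-dimethylhepta-3,5-dien-1-yl]oxy}(tert-butyl)dimethylsilane F8, which is used at once to alkylate the lithium enolate of ethyl acetate (LDA, THF/DMPU, −78 °C) to give 8.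

Step 14 (final methylenation) is the third risk. It exposes the most advanced compound, a β-peroxy ester with an acidic C2–H, to aqueous base, so retro-oxa-Michael ring opening, ester hydrolysis or further reaction of the enone are possible. Fallback, setting out from 16 and returning at 21, reorders the endgame so that the base step is run before the ester exists. Alcohol 16 is treated with HCHO/K2CO3 to give the enone alcohol (2R)-2-[(3S,6R)-6-(8-hydroxy-8-methyl-4-methylidene-3-oxononyl)-6-methyl-1,2-dioxan-3-yl]propan-1-ol F9. TEMPO/PhI(OAc)2 oxidation gives the enone acid (2S)-2-[(3S,6R)-6-(8-hydroxy-8-methyl-4-methylidene-3-oxononyl)-6-methyl-1,2-dioxan-3-yl]propanoic acid F10. This is esterified with MeI/KHCO3 in DMF (no diazoalkane, which would add to the enone) to give 21.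

Further compounds
F1 | step 10 | (2R,3R)-1-[(tert-butyldimethylsilyl)oxy]-2-methylhex-5-en-3-ol | C=CC[C@H]([C@H](C)CO[Si](C)(C)C(C)(C)C)O
F2 | step 10 | diethyl (2-hydroxy-2,10-dimethyl-7-oxoundec-10-en-6-yl)phosphonate | C=C(C)CCC(=O)C(CCCC(C)(C)O)P(=O)(OCC)OCC
F3 | step 10 | diethyl [(13R,14R)-15-[(tert-butyldimethylsilyl)oxy]-2,13-dihydroxy-2,10,14-trimethyl-7-oxopentadec-10-en-6-yl]phosphonate (E/Z mixture) | CCOP(=O)(OCC)C(CCCC(C)(C)O)C(=O)CCC(C)=CC[C@H]([C@H](C)CO[Si](C)(C)C(C)(C)C)O
F4 | step 10 | diethyl [(13R,14R)-15-[(tert-butyldimethylsilyl)oxy]-2-hydroxy-13-(methanesulfonyloxy)-2,10,14-trimethyl-7-oxopentadec-10-en-6-yl]phosphonate | CCOP(=O)(OCC)C(CCCC(C)(C)O)C(=O)CCC(C)=CC[C@H]([C@H](C)CO[Si](C)(C)C(C)(C)C)OS(C)(=O)=O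
F5 | step 10 | diethyl [(13R,14R)-15-[(tert-butyldimethylsilyl)oxy]-2-hydroxy-13-(methanesulfonyloxy)-2,10,14-trimethyl-7-oxo-10-[(triethylsilyl)peroxy]pentadecan-6-yl]phosphonate (C10 epimers) | CCOP(=O)(OCC)C(CCCC(C)(C)O)C(=O)CCC(C)(OO[Si](CC)(CC)CC)CC[C@H]([C@H](C)CO[Si](C)(C)C(C)(C)C)OS(C)(=O)=O
F6 | step 5 | ethyl (2E,4E,6S)-7-[(tert-butyldimethylsilyl)oxy]-2,6-dimethylhepta-2,4-dienoate | CCOC(=O)/C(C)=C/C=C/[C@H](C)CO[Si](C)(C)C(C)(C)C
F7 | step 5 | (2E,4E,6S)-7-[(tert-butyldimethylsilyl)oxy]-2,6-dimethylhepta-2,4-dien-1-ol | OC/C(C)=C/C=C/[C@H](C)CO[Si](C)(C)C(C)(C)C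
F8 | step 5 | {[(2S,3E,5E)-7-bromo-2,6-dimethylhepta-3,5-dien-1-yl]oxy}(tert-butyl)dimethylsilane | BrC/C(C)=C/C=C/[C@H](C)CO[Si](C)(C)C(C)(C)C
F9 | step 14 | (2R)-2-[(3S,6R)-6-(8-hydroxy-8-methyl-4-methylidene-3-oxononyl)-6-methyl-1,2-dioxan-3-yl]propan-1-ol | C=C(CCCC(C)(C)O)C(=O)CC[C@@]1(C)CC[C@@H]([C@H](C)CO)OO1
F10 | step 14 | (2S)-2-[(3S,6R)-6-(8-hydroxy-8-methyl-4-methylidene-3-oxononyl)-6-methyl-1,2-dioxan-3-yl]propanoic acid | C=C(CCCC(C)(C)O)C(=O)CC[C@@]1(C)CC[C@@H]([C@H](C)C(=O)O)OO1
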